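**Plan**
- Retrosynthetic cuts, in order: C8–CHO (formylation ortho to the 7-OH); C3–C9 (coupling of a 3-bromochromone with the ring B benzylzinc); C2–C3 and C3–C4 together (C3 leaves as a dihalocarbene carbon); C4–C4a and O1–C2 (aryloxyacetic acid); C8a–O1 (arene C–H oxidation).
- Enabling feature: in the pyranone ring O1–C2–C3–C4–C4a–C8a, C3 lies between C2 (bonded to O1) and C4 (bearing the carbonyl oxygen). Without C3 the ring is the five-membered O1–C2–C4–C4a–C8a ring of a benzofuran-3-one. Its silyl enol ether has a C2=C4 double bond with an oxygen donor on each carbon, which suits both an electrophilic carbene and the ionisation that follows.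
- Forward order: ring A is bought as 2,6-dimethoxytoluene. The furanone ring closes on a mirror-symmetric aryloxyacetic acid, so only one regioisomer is possible. CBr2 enlarges the furan to the pyranone and leaves Br on C3. Ring B is joined last through C9.
- Oxygen pattern: methyl ethers carry ring A through the acid and carbene chemistry. Both are cleaved before ring B arrives, and the difference between the chelated 5-OH and the free 7-OH places MOM on O7 and methyl on O5.
- Stereochemistry: the target has no stereocentre. The only stereocentres of the route (a racemic, cis-fused cyclopropane) are made and destroyed within the key step.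

Key step: step 5

Remark: chromone numbering (O1, C2, C3, C4=O, C4a, C5–C8, C8a; C9 benzylic) is used for the chromones and benzofuran numbering for the benzofuranone and its silyl ether. Benzofuran C2 and C3 become chromone C2 and C4.

Step 1
Reactants: 1 2,6-dimethoxytoluene (1,3-dimethoxy-2-methylbenzene)
Product: 3 3,5-dimethoxy-4-methylphenol, via aryl pinacol boronate 2 (not isolated)
Conditions: B2pin2 (1.0 equiv), [Ir(OMe)(cod)]2 (1 mol%), dtbpy (2 mol%), THF, 80 °C; then 30% aq H2O2, NaOH, 0 °C; HCl to pH 5
Reagents that add atoms: hydrogen peroxide, OO (phenol oxygen); bis(pinacolato)diboron, CC1(C)OB(OC1(C)C)B1OC(C)(C)C(C)(C)O1 (boryl group of 2 only)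
Why: Iridium-catalysed aromatic C–H borylation (Hartwig–Miyaura type) is sterically governed, C5–H is the only ring C–H of 1 without an ortho substituent, and the boronate is oxidised at the same carbon to the phenol in one flask.

Step 2
Reactants: 3 3,5-dimethoxy-4-methylphenol; 4 ethyl bromoacetate
Product: 6 (3,5-dimethoxy-4-methylphenoxy)acetic acid, via ethyl aryloxyacetate 5 (not isolated)
Conditions: K2CO3, acetone, reflux; then 2 M aq NaOH, EtOH, rt; HCl to pH 2
Reagents that add atoms: ethyl bromoacetate 4, CCOC(=O)CBr; sodium hydroxide, [Na+].[OH-] (acid OH oxygen)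
Why: Williamson etherification of the phenoxide with a primary alpha-halo ester, followed by saponification of the crude ester, is the routine entry to aryloxyacetic acids.

Step 3
Reactants: 6 (3,5-dimethoxy-4-methylphenoxy)acetic acid
Product: 7 4,6-dimethoxy-5-methyl-1-benzofuran-3(2H)-one
Conditions: P2O5/MeSO3H (Eaton's reagent), 25–50 °C
Reagents that add atoms: none
Why: In this intramolecular Friedel–Crafts acylation the tether reaches only the two positions ortho to its own oxygen, which are equivalent by symmetry and activated by three oxygen donors, and methyl ethers tolerate the strong acid, as is known for 3,5-dimethoxyphenoxyacetic acid.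

Step 4
Reactants: 7 4,6-dimethoxy-5-methyl-1-benzofuran-3(2H)-one
Product: 8 tert-butyl[(4,6-dimethoxy-5-methyl-1-benzofuran-3-yl)oxy]dimethylsilane (TBS enol ether)
Conditions: TBSOTf, Et3N, CH2Cl2, 0 °C
Reagents that add atoms: tert-butyldimethylsilyl triflate, CC(C)(C)[Si](C)(C)OS(=O)(=O)C(F)(F)F
Why: Soft enolisation with a silyl triflate and an amine base gives O-silylation, favoured here by the acidity of C2–H and the gain of benzofuran aromaticity, as is standard for benzofuran-3-ones.

Step 5
Reactants: 8 tert-butyl[(4,6-dimethoxy-5-methyl-1-benzofuran-3-yl)oxy]dimethylsilane; 9 bromoform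
Product: 12 3-bromo-5,7-dimethoxy-6-methyl-4H-chromen-4-one, via dibromocyclopropane adduct 10 (not isolated), via 4-siloxybenzopyrylium bromide 11 (not isolated)
Conditions: CHBr3 (3 equiv), KOtBu (2.5 equiv, slow addition), hexane/toluene, −20 °C to rt
Reagents that add atoms: bromoform 9, BrC(Br)Br
Why: Proposed new method: alpha-elimination of HBr from bromoform gives dibromocarbene, which adds in a concerted (2+1) cheletropic step to the benzofuran C2=C3 bond of 8 to give the cis-fused dibromocyclopropane 10. The endo bromide of this strained bicyclo[3.1.0] unit ionises while the bond shared by the two rings (old C2–C3) opens in a disrotatory two-electron electrocyclic process, pushed by the ring oxygen on one terminus and the siloxy oxygen on the other and rewarded by the aromaticity of the 4-siloxybenzopyrylium ion 11; bromide then removes the silyl group and leaves 12, in which the carbene carbon is C3, bonded to C2 and C4 and still carrying one bromine. The six-membered pyranone is thus closed by ring enlargement (cycloaddition, then electrocyclic opening of the fused bond), not by cyclisation of a chain. The two stereocentres of 10 are racemic, held cis by the ring fusion and erased in 11, so nothing has to be controlled. The closest known reaction types are the dihalocarbene ring expansion of cyclic silyl enol ethers to 2-halo enones, the dihalocarbene expansion of benzofurans to 3-halochromenes and the Ciamician–Dennstedt expansion of indoles to 3-haloquinolines; new here is only their combination in a 3-siloxybenzofuran. The step needs the carbene to choose the enol ether bond over the dimethoxyarene and to be faster than desilylation of 8 or base attack at C2 of 12, which is secured by the two oxygen donors on that bond, by methyl ethers that offer no activated benzylic C–H for insertion, by the bulky TBS group and by adding KOtBu slowly to an excess of bromoform in a non-polar medium.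

Step 6
Reactants: 12 3-bromo-5,7-dimethoxy-6-methyl-4H-chromen-4-one
Product: 13 3-bromo-5,7-dihydroxy-6-methyl-4H-chromen-4-one
Conditions: BBr3 (4 equiv), CH2Cl2, −78 °C to rt; then H2O
Reagents that add atoms: none
Why: Lewis-acid aryl methyl ether cleavage with BBr3 is standard for 5,7-dimethoxychromones, leaves the vinylic C–Br bond and the pyranone alone, and is run before ring B arrives so that the ring B methoxy group is never exposed to it.

Step 7
Reactants: 13 3-bromo-5,7-dihydroxy-6-methyl-4H-chromen-4-one
Product: 14 3-bromo-5-hydroxy-7-(methoxymethoxy)-6-methyl-4H-chromen-4-one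
Conditions: MOMCl (1.1 equiv), iPr2NEt, CH2Cl2/DMF, 0 °C to rt
Reagents that add atoms: chloromethyl methyl ether, COCCl
Why: This chemoselective O-alkylation works because the 5-OH is locked in a six-membered hydrogen bond to C4=O and flanked by the C6 methyl, so one equivalent of MOMCl meets only the more acidic free 7-OH, as is established for 5,7-dihydroxychromones.

Step 8
Reactants: 14 3-bromo-5-hydroxy-7-(methoxymethoxy)-6-methyl-4H-chromen-4-one
Product: 15 3-bromo-5-methoxy-7-(methoxymethoxy)-6-methyl-4H-chromen-4-one
Conditions: MeI (excess), K2CO3, acetone, reflux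
Reagents that add atoms: iodomethane, CI
Why: Williamson methylation of a chelated 5-hydroxychromone proceeds with excess MeI and anhydrous carbonate, a base too poorly nucleophilic to attack C2 of the bromochromone, and the MOM acetal is stable to base.

Step 9
Reactants: 16 4-methoxybenzyl chloride
Product: 17 4-methoxybenzylzinc chloride (THF solution, LiCl-solubilised, titrated and used as such)
Conditions: Zn dust, LiCl, THF, 25 °C
Reagents that add atoms: zinc, [Zn]
Why: Direct oxidative insertion of LiCl-activated zinc into a benzylic C–Cl bond is a known, mild preparation of benzylic zinc chlorides that keeps Wurtz-type coupling low.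

Step 10
Reactants: 15 3-bromo-5-methoxy-7-(methoxymethoxy)-6-methyl-4H-chromen-4-one; 17 4-methoxybenzylzinc chloride
Product: 18 5-methoxy-3-(4-methoxybenzyl)-7-(methoxymethoxy)-6-methyl-4H-chromen-4-one
Conditions: Pd(OAc)2 (2 mol%), SPhos (4 mol%), THF, 25–40 °C
Reagents that add atoms: 4-methoxybenzylzinc chloride 17, COc1ccc(C[Zn]Cl)cc1
Why: In this Negishi sp2–sp3 cross-coupling zerovalent palladium inserts readily into the C–Br bond of the alpha-bromo enone, the benzyl group has no beta-hydrogen, and the soft organozinc does not add to C2 or C4.

Step 11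
Reactants: 18 5-methoxy-3-(4-methoxybenzyl)-7-(methoxymethoxy)-6-methyl-4H-chromen-4-one
Product: 19 7-hydroxy-5-methoxy-3-(4-methoxybenzyl)-6-methyl-4H-chromen-4-one
Conditions: HCl (cat.), MeOH, 50 °C
Reagents that add atoms: none
Why: Acid-catalysed transacetalisation removes the MOM group and traps its methylene unit in methanol, while both methyl ethers and the C2=C3 bond, which a hydrogenolytic deprotection would endanger, are untouched.

Step 12
Reactants: 19 7-hydroxy-5-methoxy-3-(4-methoxybenzyl)-6-methyl-4H-chromen-4-one
Product: 21 7-hydroxy-5-methoxy-3-(4-methoxybenzyl)-6-methyl-4-oxo-4H-chromene-8-carbaldehyde (target), via 8-aldimine 20 (not isolated)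
Conditions: (CH2)6N4, AcOH, 100 °C; then 3 M aq HCl, 70 °C
Reagents that add atoms: hexamethylenetetramine, C1N2CN3CN1CN(C2)C3 (formyl carbon); water, O (formyl oxygen)
Why: The Duff reaction (ortho-aminomethylation, internal hydride shift to the imine, hydrolysis) is known to formylate 7-hydroxychromones and isoflavones at C8, here the only free position ortho to the phenol, and in acetic acid only phenols react, so the anisole ring B is spared.

**Compound list**
1 | 2,6-dimethoxytoluene (1,3-dimethoxy-2-methylbenzene) | COc1cccc(OC)c1C | starting material
2 | 2-(3,5-dimethoxy-4-methylphenyl)-4,4,5,5-tetramethyl-1,3,2-dioxaborolane | COc1cc(cc(OC)c1C)B1OC(C)(C)C(C)(C)O1 | intermediate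
3 | 3,5-dimethoxy-4-methylphenol | COc1cc(O)cc(OC)c1C | intermediate
4 | ethyl bromoacetate | CCOC(=O)CBr | starting material
5 | ethyl (3,5-dimethoxy-4-methylphenoxy)acetate | CCOC(=O)COc1cc(OC)c(C)c(OC)c1 | intermediate
6 | (3,5-dimethoxy-4-methylphenoxy)acetic acid | OC(=O)COc1cc(OC)c(C)c(OC)c1 | intermediate
7 | 4,6-dimethoxy-5-methyl-1-benzofuran-3(2H)-one | COc1cc2OCC(=O)c2c(OC)c1C | intermediate
8 | tert-butyl[(4,6-dimethoxy-5-methyl-1-benzofuran-3-yl)oxy]dimethylsilane | COc1cc2occ(O[Si](C)(C)C(C)(C)C)c2c(OC)c1C | intermediate
9 | bromoform | BrC(Br)Br | starting material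
10 | rac-1,1-dibromo-6b-[(tert-butyldimethylsilyl)oxy]-4,6-dimethoxy-5-methyl-1a,6b-dihydro-1H-cyclopropa[b][1]benzofuran (cis ring fusion, H-1a and the siloxy group on the same face; one enantiomer drawn) | COc1cc2O[C@H]3C(Br)(Br)[C@@]3(O[Si](C)(C)C(C)(C)C)c2c(OC)c1C | intermediate
11 | 3-bromo-4-[(tert-butyldimethylsilyl)oxy]-5,7-dimethoxy-6-methylchromenylium bromide | COc1cc2[o+]cc(Br)c(O[Si](C)(C)C(C)(C)C)c2c(OC)c1C.[Br-] | intermediate
12 | 3-bromo-5,7-dimethoxy-6-methyl-4H-chromen-4-one | COc1cc2occ(Br)c(=O)c2c(OC)c1C | intermediate
13 | 3-bromo-5,7-dihydroxy-6-methyl-4H-chromen-4-one | Cc1c(O)cc2occ(Br)c(=O)c2c1O | intermediate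
14 | 3-bromo-5-hydroxy-7-(methoxymethoxy)-6-methyl-4H-chromen-4-one | COCOc1cc2occ(Br)c(=O)c2c(O)c1C | intermediate
15 | 3-bromo-5-methoxy-7-(methoxymethoxy)-6-methyl-4H-chromen-4-one | COCOc1cc2occ(Br)c(=O)c2c(OC)c1C | intermediate
16 | 4-methoxybenzyl chloride | COc1ccc(CCl)cc1 | starting material
17 | 4-methoxybenzylzinc chloride | COc1ccc(C[Zn]Cl)cc1 | intermediate
18 | 5-methoxy-3-(4-methoxybenzyl)-7-(methoxymethoxy)-6-methyl-4H-chromen-4-one | COCOc1cc2occ(Cc3ccc(OC)cc3)c(=O)c2c(OC)c1C | intermediate
19 | 7-hydroxy-5-methoxy-3-(4-methoxybenzyl)-6-methyl-4H-chromen-4-one | COc1ccc(Cc2coc3cc(O)c(C)c(OC)c3c2=O)cc1 | intermediate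
20 | 7-hydroxy-8-(iminomethyl)-5-methoxy-3-(4-methoxybenzyl)-6-methyl-4H-chromen-4-one (simplest form of the hexamine-derived imine) | COc1ccc(Cc2coc3c(C=N)c(O)c(C)c(OC)c3c2=O)cc1 | intermediate
21 | 7-hydroxy-5-methoxy-3-(4-methoxybenzyl)-6-methyl-4-oxo-4H-chromene-8-carbaldehyde | COc1ccc(Cc2coc3c(C=O)c(O)c(C)c(OC)c3c2=O)cc1 | target

Total step count: 12. Longest linear sequence: 11 (steps 1–8 and 10–12; step 9 is the side branch).

**Steps most likely to fail**

1. Step 5.
   - What may go wrong: tert-butoxide may strip the silyl group before the carbene arrives. The peri methoxy and TBS groups may slow the cycloaddition to a double bond that is partly aromatic. Nucleophiles in the flask may add to C2 of the pyrylium ion or of the bromochromone and open the ring.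
   - Fallback: it gives up the ring enlargement and uses the established enaminone route to 3-halochromones, setting out from 3. Friedel–Crafts/Fries-type C-acetylation (Ac2O, BF3·OEt2, 90 °C) can only strike the two equivalent positions ortho to the hydroxyl and should give 1-(6-hydroxy-2,4-dimethoxy-3-methylphenyl)ethan-1-one F1. Heating with N,N-dimethylformamide dimethyl acetal should give the enaminone (E)-3-(dimethylamino)-1-(6-hydroxy-2,4-dimethoxy-3-methylphenyl)prop-2-en-1-one F2. Bromine in CHCl3 at 0 °C brominates the alpha carbon, the phenol closes onto the iminium carbon and dimethylamine is lost, which comes back to the route at 12.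

2. Step 12.
   - What may go wrong: aminomethylation of a phenol deactivated by the pyranone carbonyl may be sluggish. The internal redox to the imine may stay incomplete. Liberated ammonia may attack C2 and open the pyranone.
   - Fallback: it replaces electrophilic formylation by halogenation and carbonylation, setting out from 19. Iodination with NIS in DMF, directed by the 7-OH to its only free ortho position, should give 7-hydroxy-8-iodo-5-methoxy-3-(4-methoxybenzyl)-6-methyl-4H-chromen-4-one F3. Palladium-catalysed reductive carbonylation (Pd(OAc)2, dppp, CO, Et3SiH, DMF, 70 °C) should convert the C–I bond into the formyl group and arrive at 21.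

3. Step 10.
   - What may go wrong: homocoupling of the electron-rich benzylzinc reagent, protodebromination of the chromone, or slow transmetalation next to the crowded carbonyl may erode the coupling.
   - Fallback: it reverses the polarity of the partners, setting out from 15. Zinc insertion (Zn dust, LiCl, THF) into the carbonyl-activated C3–Br bond should give [5-methoxy-7-(methoxymethoxy)-6-methyl-4-oxo-4H-chromen-3-yl]zinc bromide F4; 3-zincated chromones are known, stable coupling partners. This is coupled with the benzylic chloride 16 under Pd(OAc)2/SPhos and comes back to the route at 18.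

**Further compounds**
F1 | step 5 | 1-(6-hydroxy-2,4-dimethoxy-3-methylphenyl)ethan-1-one | CC(=O)c1c(O)cc(OC)c(C)c1OC
F2 | step 5 | (E)-3-(dimethylamino)-1-(6-hydroxy-2,4-dimethoxy-3-methylphenyl)prop-2-en-1-one | CN(C)/C=C/C(=O)c1c(O)cc(OC)c(C)c1OC
F3 | step 12 | 7-hydroxy-8-iodo-5-methoxy-3-(4-methoxybenzyl)-6-methyl-4H-chromen-4-one | COc1ccc(Cc2coc3c(I)c(O)c(C)c(OC)c3c2=O)cc1
F4 | step 10 | [5-methoxy-7-(methoxymethoxy)-6-methyl-4-oxo-4H-chromen-3-yl]zinc bromide | COCOc1cc2occ([Zn]Br)c(=O)c2c(OC)c1C
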